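**Retrosynthetic overview**
- Feature: in the single six-membered ring the oxygens at C2 (OMe) and C4 (C=O) are meta to each other and the C25 chain sits at C6. This is the 1,3-dioxygenated 5-alkyl pattern of a tetraketide alkylresorcinol. The C5 methyl stands where the polyketide carboxyl carbon was, and the C1 oxygen is a late addition.
- Quinone ⇒ 5-methoxy-2-methyl-3-pentacosylphenol (para-oxidation at C1) ⇒ methyl 2-hydroxy-4-methoxy-6-pentacosylbenzoate (ester carbon reduced to the C5 methyl) ⇒ methyl 2,4-dihydroxy-6-pentacosylbenzoate.
- Key disconnection: ring bond C5–C6, opened to linear methyl 3,5,7-trioxodotriacontanoate (its C2 adds to its C7 ketone). This is the only ring formed.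
- Triketo ester ⇒ diketo-dioxinone (ketene release, methanol capture) ⇒ 2,2,6-trimethyl-4H-1,3-dioxin-4-one + acetyl chloride + hexacosanoic acid, the acid used as its N-methoxy-N-methyl amide.

Key step: step 5

Remark: target numbering is C1 = carbonyl between C2 (OMe) and C6 (pentacosyl), C3–H, C4 = second carbonyl, C5–CH3; the target has no stereocentre; the 1,3-dicarbonyl compounds 6, 8 and 10 are drawn as keto forms although they are largely enolised; all C25/C26 compounds are waxy and are handled in warm THF or in CH2Cl2.

**Step 1**
Reactants: 1 hexacosanoic acid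
Product: 3 N-methoxy-N-methylhexacosanamide, via hexacosanoyl imidazolide 2 (not isolated)
Conditions: CDI, THF, 50 °C; then MeNH(OMe)·HCl, 50 °C → rt
Reagents that add atoms: N,O-dimethylhydroxylamine hydrochloride, CNOC.Cl; 1,1'-carbonyldiimidazole, O=C(n1ccnc1)n1ccnc1 (gives only the imidazolyl group of intermediate 2)
Why: Nucleophilic acyl substitution through the imidazolide should give the amide cleanly, since the liberated imidazole frees the amine from its hydrochloride and warm THF keeps the C26 chain dissolved.

**Step 2**
Reactants: 4 2,2,6-trimethyl-4H-1,3-dioxin-4-one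
Product: 6 2,2-dimethyl-6-(2-oxopropyl)-4H-1,3-dioxin-4-one, via lithium dienolate 5 (not isolated)
Conditions: LiN(SiMe3)2, THF, −78 °C; then AcCl (0.5 equiv relative to 5), −78 → −20 °C; 1 M HCl
Reagents that add atoms: acetyl chloride, CC(=O)Cl; LiN(SiMe3)2, [Li+].C[Si](C)(C)[N-][Si](C)(C)C (gives only the lithium of intermediate 5)
Why: Deprotonation of the C6 methyl gives the extended dienolate, which is C-acylated at its γ-carbon (vinylogous Claisen acylation); the dienolate is used in twofold excess because 6 is more acidic than 4 and consumes one equivalent as base.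

**Step 3**
Reactants: 6 2,2-dimethyl-6-(2-oxopropyl)-4H-1,3-dioxin-4-one; 3 N-methoxy-N-methylhexacosanamide
Product: 8 2,2-dimethyl-6-(2,4-dioxononacosyl)-4H-1,3-dioxin-4-one, via dilithium dianion 7 (not isolated)
Conditions: LiN(i-Pr)2 (2.1 equiv per 6), THF, −78 → −40 °C; then 3 (0.7 equiv, warm THF solution), −40 → 0 °C; 1 M HCl
Reagents that add atoms: LiN(i-Pr)2, [Li+].CC(C)[N-]C(C)C (gives only the lithium of intermediate 7; no atom of it stays in 8)
Why: The 1,3-dicarbonyl-type dianion reacts at its last-formed terminal carbon (dianion Claisen acylation), and the N-methoxy-N-methyl amide releases the new ketone only on the acidic quench, so over-addition and proton exchange with the more acidic product should be suppressed, as they would not be with the acid chloride.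

**Step 4**
Reactants: 8 2,2-dimethyl-6-(2,4-dioxononacosyl)-4H-1,3-dioxin-4-one
Product: 10 methyl 3,5,7-trioxodotriacontanoate, via acylketene 9 (not isolated)
Conditions: MeOH (10 equiv), PhMe, 110 °C, sealed tube; concentrate, use crude
Reagents that add atoms: methanol, CO
Why: Thermal retro-hetero-Diels–Alder fragmentation of the dioxinone expels acetone, and the excess methanol should capture the acylketene faster than the internal C5 enol can lactonise it to a 4-hydroxy-2-pyranone.

**Step 5**
Reactants: 10 methyl 3,5,7-trioxodotriacontanoate
Product: 12 methyl 2,4-dihydroxy-6-pentacosylbenzoate, via cyclic aldol adduct 11 (not isolated)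
Conditions: K2CO3 (2 equiv), MeOH–THF, rt; then HCl in MeOH to pH 2, rt
Reagents that add atoms: none
Why: K2CO3 ionises only the doubly activated methylenes C2, C4 and C6 of 10; of these enolates the C2 enolate, with its C2=C3 bond inside the forming ring, adds to the C7 ketone, makes the C2–C7 bond (ring bond C5–C6 of the target) and gives the tertiary aldol 11. The closest known reaction type is the biomimetic intramolecular aldol condensation and aromatisation of 3,5,7-triketo esters to 6-alkylresorcylates, and the one carbocycle closes in the geometrically favoured 6-(enolendo)-exo-trig mode. E1cB loss of the tertiary hydroxyl, completed by the methanolic HCl, and enolisation of the C3 and C5 ketones give the benzene ring, so the reversible aldol is drained irreversibly towards 12. The two stereocentres of 11 are erased in this aromatisation, so no stereocentre remains to be controlled. The step needs chemoselectivity for aldol closure over Claisen closure (C6 onto the ester carbon C1, the way to an acylphloroglucinol) and over O-cyclisation to pyranones. The substrate secures it because a ketone carbonyl is a much better electrophile than the ester, which is further deactivated within the C1–C3 enolate, because carbonate in methanol does not force methoxide expulsion, and because acid is admitted only after the C–C bond exists, which shuts out acid-promoted 4-pyranone formation.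

**Step 6**
Reactants: 12 methyl 2,4-dihydroxy-6-pentacosylbenzoate
Product: 13 methyl 2-hydroxy-4-methoxy-6-pentacosylbenzoate
Conditions: MeI (1.05 equiv), K2CO3 (1.1 equiv), acetone, reflux
Reagents that add atoms: iodomethane, CI
Why: In this Williamson-type O-methylation the 2-hydroxyl is held in a hydrogen bond to the ester carbonyl, so one equivalent of MeI should alkylate only the free and more acidic 4-hydroxyl, the oxygen that becomes the C2 methoxy group of the target.

**Step 7**
Reactants: 13 methyl 2-hydroxy-4-methoxy-6-pentacosylbenzoate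
Product: 14 2-(hydroxymethyl)-5-methoxy-3-pentacosylphenol
Conditions: LiAlH4 (3 equiv), THF, 0 °C → reflux; aq. KNaC4H4O6 (tartrate) work-up
Reagents that add atoms: none
Why: Hydride reduction of the ester, with heating because the ester is hindered and deactivated by the phenoxide, should give the salicyl-type alcohol, and any over-reduction through the ortho-quinone methide only anticipates step 8.

**Step 8**
Reactants: 14 2-(hydroxymethyl)-5-methoxy-3-pentacosylphenol
Product: 15 5-methoxy-2-methyl-3-pentacosylphenol
Conditions: Et3SiH (5 equiv), CF3CO2H, CH2Cl2 (dilute), 0 °C → rt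
Reagents that add atoms: none
Why: In this ionic hydrogenation the acid ionises the benzylic alcohol to a cation stabilised by the ortho hydroxyl and the para methoxy group, and the excess silane should deliver hydride faster than a second arene can attack.

**Step 9**
Reactants: 15 5-methoxy-2-methyl-3-pentacosylphenol
Product: 16 2-methoxy-5-methyl-6-pentacosylcyclohexa-2,5-diene-1,4-dione (target)
Conditions: (KSO3)2NO (2.5 equiv), aq. Na2HPO4/KH2PO4 buffer (pH 7), methyltrioctylammonium chloride (cat.), CH2Cl2–H2O, rt
Reagents that add atoms: potassium nitrosodisulfonate (KSO3)2NO, [K+].[K+].[O-]S(=O)(=O)N([O])S(=O)(=O)[O-]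
Why: In this Teuber oxidation one nitrosodisulfonate radical removes the phenolic hydrogen and a second bonds through oxygen to the free para carbon (C1 of the target), loss of imidodisulfonate then gives the para-quinone, the carbon para to the methoxy group is blocked by methyl, and the ammonium salt carries the oxidant to the lipophilic phenol.

**Compound list**
1 | hexacosanoic acid | CCCCCCCCCCCCCCCCCCCCCCCCCC(=O)O | starting material
2 | 1-(1H-imidazol-1-yl)hexacosan-1-one (hexacosanoyl imidazolide) | CCCCCCCCCCCCCCCCCCCCCCCCCC(=O)n1ccnc1 | intermediate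
3 | N-methoxy-N-methylhexacosanamide | CCCCCCCCCCCCCCCCCCCCCCCCCC(=O)N(C)OC | intermediate
4 | 2,2,6-trimethyl-4H-1,3-dioxin-4-one | CC1=CC(=O)OC(C)(C)O1 | starting material
5 | lithium 2,2-dimethyl-6-methylidene-6H-1,3-dioxin-4-olate (lithium dienolate of 4) | [Li+].C=C1C=C([O-])OC(C)(C)O1 | intermediate
6 | 2,2-dimethyl-6-(2-oxopropyl)-4H-1,3-dioxin-4-one | CC(=O)CC1=CC(=O)OC(C)(C)O1 | intermediate
7 | dilithium dianion of 6 (C1' and terminal CH3 deprotonated) | [Li+].[Li+].C=C([O-])C=C1C=C([O-])OC(C)(C)O1 | intermediate
8 | 2,2-dimethyl-6-(2,4-dioxononacosyl)-4H-1,3-dioxin-4-one | CCCCCCCCCCCCCCCCCCCCCCCCCC(=O)CC(=O)CC1=CC(=O)OC(C)(C)O1 | intermediate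
9 | dotriacont-1-ene-1,3,5,7-tetrone (acylketene) | CCCCCCCCCCCCCCCCCCCCCCCCCC(=O)CC(=O)CC(=O)C=C=O | intermediate
10 | methyl 3,5,7-trioxodotriacontanoate | CCCCCCCCCCCCCCCCCCCCCCCCCC(=O)CC(=O)CC(=O)CC(=O)OC | intermediate
11 | methyl 2-hydroxy-4,6-dioxo-2-pentacosylcyclohexane-1-carboxylate (stereoisomer mixture, both centres lost on aromatisation) | CCCCCCCCCCCCCCCCCCCCCCCCCC1(O)CC(=O)CC(=O)C1C(=O)OC | intermediate
12 | methyl 2,4-dihydroxy-6-pentacosylbenzoate | CCCCCCCCCCCCCCCCCCCCCCCCCc1cc(O)cc(O)c1C(=O)OC | intermediate
13 | methyl 2-hydroxy-4-methoxy-6-pentacosylbenzoate | CCCCCCCCCCCCCCCCCCCCCCCCCc1cc(OC)cc(O)c1C(=O)OC | intermediate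
14 | 2-(hydroxymethyl)-5-methoxy-3-pentacosylphenol | CCCCCCCCCCCCCCCCCCCCCCCCCc1cc(OC)cc(O)c1CO | intermediate
15 | 5-methoxy-2-methyl-3-pentacosylphenol | CCCCCCCCCCCCCCCCCCCCCCCCCc1cc(OC)cc(O)c1C | intermediate
16 | 2-methoxy-5-methyl-6-pentacosylcyclohexa-2,5-diene-1,4-dione | CCCCCCCCCCCCCCCCCCCCCCCCCC1=C(C)C(=O)C=C(OC)C1=O | target

**Step count**
Total step count: 9.
Longest linear sequence: 8 steps (steps 2–9 from 4). The branch from 1 (steps 1 and 3–9) is equally long.

**Steps most likely to fail**

1. Step 5.
   - Risk: in the freely rotating open chain, Claisen closure onto the ester, O-cyclisation to pyranones or retro-Claisen chain cleavage may outrun the aldol closure.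
   - Fallback: it sets out from 8 and closes the ring before the carboxyl group is unmasked. Et3N in CH2Cl2 at rt should enolise the side chain. The nucleophilic C5 of the intact dioxinone then adds to the distal ketone, and dehydration and enolisation give 7-hydroxy-2,2-dimethyl-5-pentacosyl-4H-1,3-benzodioxin-4-one F1. The carboxyl carbon lies trans to the side chain across the dioxinone C5=C6 bond, so Claisen closure cannot reach it, and no ketene is present to lactonise. NaOMe in MeOH–THF then opens the benzodioxinone with loss of acetone, and the route is rejoined at 12.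

2. Step 3.
   - Risk: the waxy amide may crystallise out of THF at the low temperature the dianion needs, and proton exchange may quench the dianion before acylation is complete.
   - Fallback: it sets out from 1 and 4 and replaces hard-enolate chemistry by soft enolisation.
     - (COCl)2 with catalytic DMF in warm CH2Cl2 converts 1 into hexacosanoyl chloride F2.
     - Commercial mono-allyl malonate and (COCl)2 give prop-2-enyl 3-chloro-3-oxopropanoate F3.
     - F3 acylates lithium dienolate 5 (from 4) at −78 °C to give prop-2-enyl 4-(2,2-dimethyl-4-oxo-4H-1,3-dioxin-6-yl)-3-oxobutanoate F4.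
     - MgCl2 and pyridine in CH2Cl2 at 0 °C → rt, where F2 stays dissolved, should chelate the β-keto ester and direct C-acylation to the methylene between ketone and ester. This gives prop-2-enyl 2-[(2,2-dimethyl-4-oxo-4H-1,3-dioxin-6-yl)acetyl]-3-oxooctacosanoate F5.
     - Pd(PPh3)4 (zerovalent palladium) and morpholine remove the allyl group, the β-keto acid decarboxylates, and the route is rejoined at 8.

3. Step 9.
   - Risk: electron transfer across the phase boundary may be sluggish, and phenoxyl radicals may couple with each other instead of with the oxidant.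
   - Fallback: it sets out from 15 and brings in the C1 oxygen by two-electron chemistry.
     - Vilsmeier–Haack formylation (POCl3, DMF, ClCH2CH2Cl, 0 → 60 °C; aq. NaOAc) should attack the carbon para to the hydroxyl and ortho to the methoxy group rather than the crowded carbon between the two oxygens. This gives 4-hydroxy-2-methoxy-5-methyl-6-pentacosylbenzaldehyde F6.
     - Dakin oxidation (H2O2, NaOH, THF–H2O, under N2) exchanges formyl for hydroxyl to give 2-methoxy-5-methyl-6-pentacosylbenzene-1,4-diol F7.
     - Ag2O in CH2Cl2 dehydrogenates F7, and the route is rejoined at 16.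

**Further compounds**
F1 | step 5 | 7-hydroxy-2,2-dimethyl-5-pentacosyl-4H-1,3-benzodioxin-4-one | CCCCCCCCCCCCCCCCCCCCCCCCCc1cc(O)cc2OC(C)(C)OC(=O)c12
F2 | step 3 | hexacosanoyl chloride | CCCCCCCCCCCCCCCCCCCCCCCCCC(=O)Cl
F3 | step 3 | prop-2-enyl 3-chloro-3-oxopropanoate | C=CCOC(=O)CC(=O)Cl
F4 | step 3 | prop-2-enyl 4-(2,2-dimethyl-4-oxo-4H-1,3-dioxin-6-yl)-3-oxobutanoate | C=CCOC(=O)CC(=O)CC1=CC(=O)OC(C)(C)O1
F5 | step 3 | prop-2-enyl 2-[(2,2-dimethyl-4-oxo-4H-1,3-dioxin-6-yl)acetyl]-3-oxooctacosanoate (configurationally labile methine) | CCCCCCCCCCCCCCCCCCCCCCCCCC(=O)C(C(=O)OCC=C)C(=O)CC1=CC(=O)OC(C)(C)O1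
F6 | step 9 | 4-hydroxy-2-methoxy-5-methyl-6-pentacosylbenzaldehyde | CCCCCCCCCCCCCCCCCCCCCCCCCc1c(C)c(O)cc(OC)c1C=O
F7 | step 9 | 2-methoxy-5-methyl-6-pentacosylbenzene-1,4-diol | CCCCCCCCCCCCCCCCCCCCCCCCCc1c(C)c(O)cc(OC)c1O
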